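(The numbers of this flask were chosen freely; the rest is arithmetic.)

In a one-step world, a starting material meeting a reagent ends at one equilibrium constant, and the fraction left says what there is to say. Here two steps draw on the same pair, as two sites compete for one ligand, so a second number is needed to divide what has reacted. Red and violet carry the same charges and differ by their temperature.

- red: starting material 0.12 M; reagent 0.240 M; free catalyst 0.60 mM; temperature 5 °C; time 1.0 h
- violet: starting material 0.12 M; reagent 0.240 M; free catalyst 0.60 mM; temperature 20 °C; time 1.0 h

    target + free catalyst ⇌ isomer of the product + free catalyst, rate k1*[free catalyst]*[target] forward; the back reaction follows from the equilibrium constant (k1 = 2.1 M⁻¹ s⁻¹, Ea1 = 47.0 kJ mol⁻¹)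
    starting material + reagent ⇌ target (K2 = 5.6 M⁻¹, k2 = 0.019 M⁻¹ s⁻¹, Ea2 = 51.0 kJ mol⁻¹, ΔH2 = 21.0 kJ mol⁻¹)
    free catalyst → spent catalyst (k3 = 0.0016 s⁻¹, Ea3 = 80.0 kJ mol⁻¹)
    starting material + reagent ⇌ isomer of the product (K4 = 13 M⁻¹, k4 = 0.0073 M⁻¹ s⁻¹, Ea4 = 45.0 kJ mol⁻¹, ΔH4 = −42.0 kJ mol⁻¹)
    (constants at 5 °C)

- the list of constants is for 5 °C, to be carried to other temperatures by the activation energies and enthalpies

* which of these there is most of at the end, counted by the starting material in it, red (starting material / isomer of the product / target)
* which of these there is most of at the end, counted by the starting material in it, violet (starting material / isomer of the product / target)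
* amount of the one of these that there is most of at the end, in percent of the starting material charged, red
* amount of the one of these that there is most of at the end, in percent of the starting material charged, violet

The reckoning here begins with time. In red, the forward half-lives of starting material are 2.5 min by step 2 and 0.11 h by step 4, both shorter than the 1.0 h allowed . In violet, the forward half-life of starting material by step 4, carried to its temperature, is 2.44 min, again shorter than the time. So this reckoning takes both flasks to the balance of steps 2 and 4, thermodynamic rather than kinetic control.

The split, isomer of the product over target at balance, is the constant of step 4 over that of step 2, 2.32 in red. It is also the equilibrium constant of step 1, so the catalyst speeds the exchange without moving the balance. The split moves with temperature by the difference of the enthalpies, −63.0 kJ mol⁻¹, and in violet it comes to 0.576. It stands above one in red and below one in violet, so isomer of the product should end above target in red and below it in violet.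

The fraction left comes next. Starting material is the limiting reagent, so free reagent is its charge less what the reacted starting material has taken. At balance, reacted over left equals the sum of the two constants times free reagent, a quadratic in the fraction left, as in binding with depletion. The sum is 18.6 M⁻¹ in red and 14.0 M⁻¹ in violet, which leaves 26.2 % in red and 31.1 % in violet. Dividing the reacted part by the split, red should hold most as isomer of the product, at 51.6 % of the charge. Violet should hold most as target, at 43.7 %.

The forecast gives isomer of the product at 51 % in red and target at 44 % in violet, “so the endothermic target wins there”.

After 1.00 h, red holds isomer of the product at 51.2 % with 26 % of the starting material left, and violet holds target at 43.7 % with 31.1 % left. The neighbouring flask repeats violet at 45 °C. Its sum is 18.9 M⁻¹, close to red's, so its fraction left reckons to 26.0 %. Its split, 0.0756, should put 5.20 % of the charge in isomer of the product. That flask ends with 26 % of the starting material left, 68.8 % as target and 5.20 % as isomer of the product.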